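## The problem

The target joins two oxygen heterocycles through a single methylene group. One is a lariciresinol-type oxolane (aryl at C2, hydroxymethyl at C3, the methylene arm at C4; 2R,3S,4S, so 2,3-trans and 3,4-cis). The other is a trans-2-aryl-3-hydroxymethyl-2,3-dihydrobenzofuran (2S,3R) with a methoxy group at C4 and the arm at C6. A CH2 group and a benzene ring separate the two sets of stereocentres, so neither set can steer the other. Within the oxolane, C4 can set C3 and C3 can set C2; within the dihydrofuran the trans relation is the stable one, but its absolute sense relative to the oxolane must be imposed by a reagent. The benzene ring is a resorcinol ring (oxygen at C4 and C7a) with carbon between the oxygens (C3a) and a carbon arm meta to both (C6), a pattern that electrophilic substitution of a resorcinol ether, which goes ortho and para to oxygen, does not deliver. Both benzylic C–O bonds (oxolane C2–O1 beside a p-methoxyaryl group, dihydrofuran C2–O1 beside a p-hydroxyaryl group) ionise in acid, after which such oxolanes close onto a neighbouring electron-rich ring to give aryltetralins. These bonds are also cleaved by forcing hydrogenolysis, and the free phenols do not tolerate strong oxidants. The enabling feature is that the ring C3a–C4–C5–C6–C7–C7a, read without its aromaticity, is a 5-substituted cyclohexane-1,3-dione (carbonyl carbons C4 and C7a, C3a between them, the arm on C6). This dione has a mirror plane, so closing the furan ring on either oxygen gives the same product, and the remaining carbonyl becomes the C4 methoxy group.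

## Retrosynthesis

**Protecting groups (35 ← 34 ← 33).** No skeletal bond is cut. Both phenols are carried as benzyl ethers, which survive hydride, amide bases, hot alkali and fluoride. The oxolane hydroxymethyl is a triisopropylsilyl ether because it must pass through the dione annulation, and the dihydrofuran hydroxymethyl is a tert-butyldimethylsilyl ether because it enters with a commercial aldehyde. Fluoride converts 33 into diol 34, and neutral hydrogenolysis at one atmosphere gives 35. The forward steps must leave the two benzylic ring C–O bonds intact, which mild hydrogenolysis in this lignan class does.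

**Arene from the enone ring (33 ← 32 ← 29).** The C4–O–CH3 bond and two C–H bonds are removed, leading back to tetrahydrobenzofuranone 29. A one-step oxidative aromatisation in methanol under acidic conditions would be shorter. It would, however, liberate strong acid in hot methanol beside the p-methoxybenzylic oxolane ether and a newly formed, very nucleophilic ring, which is exactly the situation that leads to aryltetralins, and it would strip the silyl ethers. The base-mediated sequence is therefore chosen: C5 enolate, selenenylation, selenoxide elimination and tautomerisation to phenol 32, then O-methylation to 33. Going back to 29 removes the arene regiochemistry problem, and the C6 stereocentre of 29 is irrelevant because it is erased.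

**Key disconnection (29 ← 26 + 27, that is 19 + 25).** The O1–C2 and C2–C3 bonds of the dihydrofuran are cut, giving oxadiene 26 and the one-carbon ylide 27. Cutting C3–C3a and O1–C2 instead (a dione plus a cinnamyl alkene) offers no handle for the absolute sense. Cutting O1–C7a requires the finished arene and brings its regiochemistry back. In the chosen cut the one-carbon partner carries both the aryl group and the chiral controller, and the four-atom partner comes from a symmetric dione. The forward reaction must give the trans ring and take its absolute sense from the sulfide. Because 26 cannot be stored, it is released in the flask from sulfone 19 while 27 is released from salt 25.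

**The two partners (19 ← 17 + 18; 25 ← 22 + 24; 22 ← 21 ← 20; 24 ← 23).** The C2–Cα bond of the dione side chain is cut, giving dione 17 and aldehyde 18, joined with a sulfinic acid that masks the alkylidene dione as 19. Salt 25 comes from benzylic bromide 24 (from commercial alcohol 23) and C2-symmetric thiolane 22. Thiolane 22 is made from diol 20 through dimesylate 21 with double inversion. Both enantiomers of the diol are articles of commerce, so either sense of induction is available.

**The dione ring (17 ← 14 + 15; 14 ← 12 + 13).** Two C–C bonds of the carbocycle are cut, giving enone 14 and malonate 15, the classical route to 5-substituted cyclohexane-1,3-diones and hence to 5-alkylresorcinols. The enone is cut at its double bond into allyl oxolane 12 and vinyl ketone 13. Cross-metathesis replaces an ozonolysis and Wittig pair by one step and keeps the oxolane side chain as a robust allyl group until then.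

**The oxolane (12 ← 11 ← 10 ← 9 ← 7 + 8).** The O1–C2 bond and the C2–C3 bond of the oxolane are cut. Aldol addition of lactone 7 to aldehyde 8 gives 9 with the new centre trans to the allyl group. Reduction gives triol 10, and acid closes the ring through the benzylic cation to 11. Because the ring is re-formed through the other hydroxymethyl group, the trans lactone gives the required 3,4-cis oxolane, and the aryl group settles trans to C3. This is the established route to this ring type; silylation then gives 12.

**The first stereocentre (7 ← 6 ← 5 ← 3 + 4; 3 ← 1 + 2).** The Cα–Cβ bond of the lactone is cut, giving imide 3 and bromoacetate 4. Evans alkylation with the (R)-auxiliary 1 sets the (S) centre of 5. Reduction to 6 and lactonisation give 7. All later oxolane centres derive from this one.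

## Roads not taken

**Alternative 1:** The dihydrobenzofuran C3–C3a bond is traced back to a chromanone. A protected (2S)-flavanone A2 from the chiral pool is treated with PhI(OAc)2 (trivalent iodine) and H2SO4 in trimethyl orthoformate. The fused aryl carbon migrates from C4 to C3 and the pyranone contracts to the trans dihydrobenzofuran ester A1.
- Merits: the reaction type is known, the C2 configuration comes with the starting material, the trans relation follows from the migration, and the oxygen pattern of the arene is that of the flavonoid.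
- Weak points: A1 carries a benzyloxy group at C6 where the target has the carbon arm. An oxygen-to-carbon exchange would be needed (debenzylation, triflation, sp2–sp3 coupling with an oxolanylmethyl metal reagent) beside an ester and a benzylic ether. Flavanones lose their C2 configuration by ring opening to the chalcone in acid or base, so A2 is at risk in the strongly acidic key step and during its protection. The ester must be reduced, and the oxolane half must still be made separately.
- Comparison: in precedent and in source of chirality this road is better than the chosen plan. The chosen plan sets against it that the C6 arm is part of the ring from the start, so no exchange at C6 and no late alkyl coupling are needed.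

**Alternative 2:** Two bonds of the benzene ring (C3a–C7a and C6–C7) are cut. In precursor A4, a 4-methoxy-2-pyrone carries the oxolanylmethyl group at C6 and, at C3, a side chain ending in an ethynyl ether. On heating, the alkyne adds across pyrone C3 and C6, CO2 is lost, and benzene and dihydrofuran rings form together to give the tetrasilyl ether A3.
- Merits: the tether fixes the regiochemistry, all five stereocentres are in place beforehand, and A3 is one desilylation from the target, a shorter endgame than that of the chosen plan.
- Weak points: the ynol ether in A4 is that of a secondary, p-oxygenated benzylic alcohol. It is hard to make, it ionises easily, and on heating it can fragment to a ketene in competition with the cycloaddition. The anti C2/C3 pair must be built separately by an asymmetric reaction on a pyrone side chain.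
- Comparison: the chosen plan sets against the shorter endgame that its two partners (17 and 25) come from robust classical reactions and that the stereo pair is created in the same step as the ring.

**Alternative 3:** The oxolane C3–C4 bond is cut. In A6, an epoxide is tethered through a cinnamyl ether whose aryl group is the complete dihydrobenzofuran. Cp2TiCl (trivalent titanium, from Cp2TiCl2 and Zn) opens the epoxide to the C3 radical, which closes 5-exo onto the alkene; reduction and protonation of the benzylic radical give A5.
- Merits: the reaction is well known for furanolignans, the oxolane hydroxymethyl emerges free, and the oxolane is made in fewer steps than by the lactone sequence chosen here.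
- Weak points: it solves the easier half. The dihydrobenzofuran, with its meta-dioxygenated arene, its two stereocentres and a vinyl handle at C6, must be supplied by another method, so the central problem is only postponed. The radical closure controls the 3,4 relation less firmly than the lactone route, and the epoxide and the benzylic ether centre need their own asymmetric steps.
- Comparison: for the oxolane alone this road is as good or better in step count. The chosen plan sets against it firm control of all three oxolane centres from one Evans centre and a direct answer to the arene problem.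

Key step: step 15

Assumption: the benzylide of (2S,5S)-2,5-dimethylthiolane is taken to add to the oxadiene on the same ylide face on which benzylides of this sulfide add to aldehydes. With inversion at the ylide carbon during ring closure this gives the (2S,3R) dihydrofuran. If the opposite sense is found, the enantiomeric sulfide, from (2S,5S)-hexane-2,5-diol, is used with no other change.

In the names below, Q stands for the (3S,4S,5R)-5-[3-(benzyloxy)-4-methoxyphenyl]-4-({[tri(propan-2-yl)silyl]oxy}methyl)oxolan-3-yl group.

## Route

Step 1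
Reactants: 1 (4R)-4-benzyl-1,3-oxazolidin-2-one; 2 pent-4-enoyl chloride
Product: 3 (4R)-4-benzyl-3-(pent-4-enoyl)-1,3-oxazolidin-2-one
Conditions: n-BuLi, THF, −78 °C; then 2, −78 → 0 °C
Reagents that add atoms: none
Why: N-Acylation of the lithiated oxazolidinone with an acid chloride is the standard entry to Evans imides; no stereocentre is formed.

Step 2
Reactants: 3 (4R)-4-benzyl-3-(pent-4-enoyl)-1,3-oxazolidin-2-one; 4 tert-butyl bromoacetate
Product: 5 tert-butyl (3S)-3-{[(4R)-4-benzyl-2-oxo-1,3-oxazolidin-3-yl]carbonyl}hex-5-enoate
Conditions: NaN(SiMe3)2, THF, −78 °C; then 4, −78 → −40 °C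
Reagents that add atoms: none
Why: Evans asymmetric alkylation: the chelated Z-enolate is alkylated on the face opposite the benzyl group of the (R)-auxiliary, which sets the (S) centre that becomes oxolane C4.

Step 3
Reactants: 5 tert-butyl (3S)-3-{[(4R)-4-benzyl-2-oxo-1,3-oxazolidin-3-yl]carbonyl}hex-5-enoate
Product: 7 (4S)-4-(prop-2-en-1-yl)oxolan-2-one, via hydroxy ester 6 (not isolated)
Conditions: LiBH4, MeOH (1 equiv), THF, 0 °C; then CF3CO2H, CH2Cl2, 0 °C → rt
Reagents that add atoms: none
Why: LiBH4 cleaves the imide reductively to the primary alcohol and spares the tert-butyl ester; acid then removes the tert-butyl group and the γ-hydroxy acid lactonises without touching the stereocentre.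

Step 4
Reactants: 7 (4S)-4-(prop-2-en-1-yl)oxolan-2-one; 8 3-(benzyloxy)-4-methoxybenzaldehyde
Product: 9 (3R,4S)-3-{[3-(benzyloxy)-4-methoxyphenyl](hydroxy)methyl}-4-(prop-2-en-1-yl)oxolan-2-one (both carbinol epimers)
Conditions: LiN(SiMe3)2, THF, −78 °C; then 8; NH4Cl aq at −78 °C
Reagents that add atoms: none
Why: Aldol addition of the lactone enolate: the aldehyde approaches anti to the C4 allyl group, so C3 is set trans to C4; the carbinol centre forms as a mixture and is reset in step 6.

Step 5
Reactants: 9 the aldol lactone
Product: 10 (2S,3S)-2-{[3-(benzyloxy)-4-methoxyphenyl](hydroxy)methyl}-3-(prop-2-en-1-yl)butane-1,4-diol (both carbinol epimers)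
Conditions: LiAlH4, THF, 0 °C
Reagents that add atoms: none
Why: Hydride reduction of a lactone to the diol; the benzyl ether and the alkene are inert.

Step 6
Reactants: 10 the triol
Product: 11 [(2R,3S,4S)-2-[3-(benzyloxy)-4-methoxyphenyl]-4-(prop-2-en-1-yl)oxolan-3-yl]methanol
Conditions: camphor-10-sulfonic acid (10 mol%), CH2Cl2, 0 °C → rt
Reagents that add atoms: none
Why: Acid-catalysed cyclodehydration as used for lariciresinol-type oxolanes: the p-methoxybenzylic alcohol ionises and the hydroxymethyl on the allyl-bearing carbon closes 5-exo (the other could only give an oxetane). Both carbinol epimers converge and the aryl group ends trans to the C3 hydroxymethyl, the more stable arrangement.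

Step 7
Reactants: 11 the oxolane alcohol
Product: 12 {[(2R,3S,4S)-2-[3-(benzyloxy)-4-methoxyphenyl]-4-(prop-2-en-1-yl)oxolan-3-yl]methoxy}tri(propan-2-yl)silane
Conditions: i-Pr3SiCl, imidazole, DMF, rt
Reagents that add atoms: chlorotri(propan-2-yl)silane, CC(C)[Si](Cl)(C(C)C)C(C)C
Why: Silylation of a primary alcohol; the triisopropylsilyl ether is chosen because it must withstand hot alkali and brief acid in step 9.

Step 8
Reactants: 12 the allyl oxolane silyl ether; 13 but-3-en-2-one
Product: 14 (3E)-5-Q-pent-3-en-2-one
Conditions: 13 (3 equiv), second-generation Hoveyda–Grubbs catalyst RuCl2(H2IMes)(=CH-C6H4-2-O-i-Pr) (5 mol%), CH2Cl2, 40 °C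
Reagents that add atoms: none
Why: Olefin cross-metathesis of a terminal alkene with an electron-poor vinyl ketone favours the E cross product and installs the methyl enone in one step.

Step 9
Reactants: 14 (3E)-5-Q-pent-3-en-2-one; 15 diethyl propanedioate
Product: 17 5-(Q-methyl)cyclohexane-1,3-dione, via keto ester 16 (not isolated)
Conditions: 15, NaOEt, EtOH, reflux; then NaOH aq, reflux; then HCl aq to pH 3, 60 °C
Reagents that add atoms: none
Why: Classical dione annulation: Michael addition of the malonate, Claisen closure of the methyl ketone enolate onto an ester to give 16, then saponification and decarboxylation of the β-keto acid. The product is a symmetric 5-substituted cyclohexane-1,3-dione, so the new ring carbon is not a stereocentre.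

Step 10
Reactants: 17 5-(Q-methyl)cyclohexane-1,3-dione; 18 {[tert-butyl(dimethyl)silyl]oxy}acetaldehyde
Product: 19 2-[2-{[tert-butyl(dimethyl)silyl]oxy}-1-(4-methylbenzenesulfonyl)ethyl]-5-(Q-methyl)cyclohexane-1,3-dione (stereoisomer mixture)
Conditions: 18, p-TolSO2H, MgSO4, CH2Cl2, rt
Reagents that add atoms: 4-methylbenzenesulfinic acid, Cc1ccc(cc1)S(O)=O
Why: Three-component Mannich-type condensation of a 1,3-dione, an aldehyde and an arenesulfinic acid: the Knoevenagel intermediate is trapped as a stable sulfone, a storable precursor of the alkylidene dione. The sulfone carbon forms as a mixture and becomes sp2 again in step 15.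

Step 11
Reactants: 20 (2R,5R)-hexane-2,5-diol
Product: 21 (2R,5R)-hexane-2,5-diyl dimethanesulfonate
Conditions: MsCl, Et3N, CH2Cl2, 0 °C
Reagents that add atoms: methanesulfonyl chloride, CS(Cl)(=O)=O
Why: Mesylation of secondary alcohols, with retention at carbon.

Step 12
Reactants: 21 the dimesylate
Product: 22 (2S,5S)-2,5-dimethylthiolane
Conditions: Na2S·9H2O, DMSO, rt → 40 °C
Reagents that add atoms: sodium sulfide, [Na+].[Na+].[S-2]
Why: Double SN2 displacement by sulfide with inversion at both carbons turns the (R,R)-dimesylate into the C2-symmetric (S,S)-thiolane.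

Step 13
Reactants: 23 [4-(benzyloxy)-3-methoxyphenyl]methanol
Product: 24 1-(benzyloxy)-4-(bromomethyl)-2-methoxybenzene
Conditions: PBr3, Et2O, 0 °C
Reagents that add atoms: phosphorus tribromide, BrP(Br)Br
Why: Standard conversion of an electron-rich benzylic alcohol into its bromide.

Step 14
Reactants: 22 (2S,5S)-2,5-dimethylthiolane; 24 the benzylic bromide
Product: 25 (2S,5S)-1-{[4-(benzyloxy)-3-methoxyphenyl]methyl}-2,5-dimethylthiolan-1-ium tetrafluoroborate
Conditions: NaBF4, CH2Cl2–H2O, rt
Reagents that add atoms: sodium tetrafluoroborate, [Na+].F[B-](F)(F)F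
Why: S-Alkylation of the sulfide by a reactive benzylic bromide with biphasic anion exchange gives a salt with a non-nucleophilic counter-ion; sulfur is not stereogenic because the thiolane is C2-symmetric.

Step 15
Reactants: 19 the sulfone adduct; 25 the thiolanium salt
Product: 29 (2S,3R)-2-[4-(benzyloxy)-3-methoxyphenyl]-3-({[tert-butyl(dimethyl)silyl]oxy}methyl)-6-(Q-methyl)-2,3,6,7-tetrahydro-1-benzofuran-4(5H)-one (both C6 epimers), via alkylidene dione 26 (not isolated), via sulfonium ylide 27 (not isolated), via betaine 28 (not isolated)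
Conditions: Cs2CO3 (3 equiv), CH2Cl2, −20 °C → rt
Reagents that add atoms: none
Why: Proposed new method: Cs2CO3 deprotonates the dione of 19, which expels the sulfinate (E1cB) to give oxadiene 26, and in parallel deprotonates 25 to benzylide 27; the ylide carbon adds to the exocyclic carbon of 26 (C2–C3 bond) to give betaine 28, whose enolate oxygen displaces the thiolane at the benzylic carbon with inversion (O1–C2 bond), a 5-exo-tet closure of the dihydrofuran ring. The closest known reaction type is the [4+1] annulation of carbonyl-stabilised sulfonium or pyridinium ylides with 2-alkylidene-1,3-diones and with ortho-quinone methides released by base from 2-(1-sulfonylalkyl)phenols, which gives trans-2,3-dihydrofurans; a semi-stabilised benzylide of a chiral sulfide has not been used in it. C3 is set in the conjugate addition and C2 in the displacement: the trans relation follows from the anti betaine (aryl and silyloxymethyl apart) and from the greater stability of the trans ring, and the absolute sense from the C2-symmetric thiolane, whose methyl group beside sulfur shields one face of the ylide as it does in epoxidations with benzylides of this sulfide. Because the parent dione is symmetric, either carbonyl oxygen closes to the same ring, so no regioselectivity is needed. O- over C-alkylation is not critical, since a spirocyclopropane from C-alkylation is a donor–acceptor cyclopropane that should ring-expand to 29. The remote oxolane centres cannot influence the new ones, so the step is reagent-controlled; the C6 centre forms as both epimers and disappears in step 16.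

Step 16
Reactants: 29 the tetrahydrobenzofuranone
Product: 32 (2S,3R)-2-[4-(benzyloxy)-3-methoxyphenyl]-3-({[tert-butyl(dimethyl)silyl]oxy}methyl)-6-(Q-methyl)-2,3-dihydro-1-benzofuran-4-ol, via selenide 30 (not isolated), via dienone 31 (not isolated)
Conditions: LiN(i-Pr)2, THF, −78 °C; PhSeCl, −78 °C; then H2O2 (30% aq), pyridine, CH2Cl2, 0 °C → rt
Reagents that add atoms: phenylselenyl chloride, Cl[Se]c1ccccc1 (its PhSe group is carried only by 30 and leaves again before 32)
Why: Kinetic deprotonation of the vinylogous ester at C5, selenenylation anti to the C6 substituent to give 30, then oxidation and selenoxide syn-elimination to cross-conjugated dienone 31, which tautomerises to the phenol. This is the standard conversion of 3-alkoxycyclohexenones into resorcinol monoethers; it is base-mediated, spares both benzylic ethers and removes the C6 stereocentre.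

Step 17
Reactants: 32 the phenol
Product: 33 the 4-methoxy-2,3-dihydro-1-benzofuran (methyl ether of 32)
Conditions: MeI, K2CO3, acetone, 50 °C
Reagents that add atoms: iodomethane, CI
Why: Williamson O-methylation of a phenol; no other acidic site is present.

Step 18
Reactants: 33 the fully protected target
Product: 34 {(2S,3R)-2-[4-(benzyloxy)-3-methoxyphenyl]-6-{[(3S,4S,5R)-5-[3-(benzyloxy)-4-methoxyphenyl]-4-(hydroxymethyl)oxolan-3-yl]methyl}-4-methoxy-2,3-dihydro-1-benzofuran-3-yl}methanol
Conditions: Bu4NF, THF, 0 °C → rt
Reagents that add atoms: none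
Why: Fluoride cleaves both primary silyl ethers and leaves the benzyl ethers untouched.

Step 19
Reactants: 34 the dibenzyl ether diol
Product: 35 {(2S,3R)-2-(4-hydroxy-3-methoxyphenyl)-6-{[(3S,4S,5R)-5-(3-hydroxy-4-methoxyphenyl)-4-(hydroxymethyl)oxolan-3-yl]methyl}-4-methoxy-2,3-dihydro-1-benzofuran-3-yl}methanol (CNP0242386.1)
Conditions: H2 (1 atm), 10% Pd/C, EtOAc–MeOH, rt
Reagents that add atoms: none
Why: Hydrogenolysis of aryl benzyl ethers over palladium at one atmosphere in a neutral solvent is much faster than cleavage of the two benzylic ring C–O bonds in lignans of this type, provided the reaction is stopped once the benzyl groups are gone.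

## Compound list

1 | (4R)-4-benzyl-1,3-oxazolidin-2-one | O=C1N[C@H](Cc2ccccc2)CO1 | starting material
2 | pent-4-enoyl chloride | C=CCCC(Cl)=O | starting material
3 | (4R)-4-benzyl-3-(pent-4-enoyl)-1,3-oxazolidin-2-one | C=CCCC(=O)N1[C@H](Cc2ccccc2)COC1=O | intermediate
4 | tert-butyl bromoacetate | CC(C)(C)OC(=O)CBr | starting material
5 | tert-butyl (3S)-3-{[(4R)-4-benzyl-2-oxo-1,3-oxazolidin-3-yl]carbonyl}hex-5-enoate | C=CC[C@@H](CC(=O)OC(C)(C)C)C(=O)N1[C@H](Cc2ccccc2)COC1=O | intermediate
6 | tert-butyl (3S)-3-(hydroxymethyl)hex-5-enoate | C=CC[C@@H](CC(=O)OC(C)(C)C)CO | intermediate (not isolated)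
7 | (4S)-4-(prop-2-en-1-yl)oxolan-2-one | C=CC[C@H]1CC(=O)OC1 | intermediate
8 | 3-(benzyloxy)-4-methoxybenzaldehyde | COc1ccc(C=O)cc1OCc1ccccc1 | starting material
9 | (3R,4S)-3-{[3-(benzyloxy)-4-methoxyphenyl](hydroxy)methyl}-4-(prop-2-en-1-yl)oxolan-2-one, both carbinol epimers | O1C[C@@H](CC=C)[C@H](C(O)c2ccc(OC)c(OCc3ccccc3)c2)C1=O | intermediate
10 | (2S,3S)-2-{[3-(benzyloxy)-4-methoxyphenyl](hydroxy)methyl}-3-(prop-2-en-1-yl)butane-1,4-diol, both carbinol epimers | OC[C@@H](CC=C)[C@H](C(O)c1ccc(OC)c(OCc2ccccc2)c1)CO | intermediate
11 | [(2R,3S,4S)-2-[3-(benzyloxy)-4-methoxyphenyl]-4-(prop-2-en-1-yl)oxolan-3-yl]methanol | COc1ccc([C@@H]2OC[C@@H](CC=C)[C@H]2CO)cc1OCc1ccccc1 | intermediate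
12 | {[(2R,3S,4S)-2-[3-(benzyloxy)-4-methoxyphenyl]-4-(prop-2-en-1-yl)oxolan-3-yl]methoxy}tri(propan-2-yl)silane | COc1ccc([C@@H]2OC[C@@H](CC=C)[C@H]2CO[Si](C(C)C)(C(C)C)C(C)C)cc1OCc1ccccc1 | intermediate
13 | but-3-en-2-one | CC(=O)C=C | starting material
14 | (3E)-5-[(3S,4S,5R)-5-[3-(benzyloxy)-4-methoxyphenyl]-4-({[tri(propan-2-yl)silyl]oxy}methyl)oxolan-3-yl]pent-3-en-2-one | COc1ccc([C@@H]2OC[C@@H](C/C=C/C(C)=O)[C@H]2CO[Si](C(C)C)(C(C)C)C(C)C)cc1OCc1ccccc1 | intermediate
15 | diethyl propanedioate | CCOC(=O)CC(=O)OCC | starting material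
16 | ethyl 2,4-dioxo-6-(Q-methyl)cyclohexane-1-carboxylate, ring stereoisomers, keto form drawn | COc1ccc([C@@H]2OC[C@@H](CC3CC(=O)CC(=O)C3C(=O)OCC)[C@H]2CO[Si](C(C)C)(C(C)C)C(C)C)cc1OCc1ccccc1 | intermediate (not isolated)
17 | 5-{[(3S,4S,5R)-5-[3-(benzyloxy)-4-methoxyphenyl]-4-({[tri(propan-2-yl)silyl]oxy}methyl)oxolan-3-yl]methyl}cyclohexane-1,3-dione | COc1ccc([C@@H]2OC[C@@H](CC3CC(=O)CC(=O)C3)[C@H]2CO[Si](C(C)C)(C(C)C)C(C)C)cc1OCc1ccccc1 | intermediate
18 | {[tert-butyl(dimethyl)silyl]oxy}acetaldehyde | O=CCO[Si](C)(C)C(C)(C)C | starting material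
19 | 2-[2-{[tert-butyl(dimethyl)silyl]oxy}-1-(4-methylbenzenesulfonyl)ethyl]-5-(Q-methyl)cyclohexane-1,3-dione, stereoisomer mixture | COc1ccc([C@@H]2OC[C@@H](CC3CC(=O)C(C(CO[Si](C)(C)C(C)(C)C)S(=O)(=O)c4ccc(C)cc4)C(=O)C3)[C@H]2CO[Si](C(C)C)(C(C)C)C(C)C)cc1OCc1ccccc1 | intermediate
20 | (2R,5R)-hexane-2,5-diol | C[C@@H](O)CC[C@@H](C)O | starting material
21 | (2R,5R)-hexane-2,5-diyl dimethanesulfonate | C[C@@H](OS(C)(=O)=O)CC[C@@H](C)OS(C)(=O)=O | intermediate
22 | (2S,5S)-2,5-dimethylthiolane | C[C@H]1CC[C@H](C)S1 | intermediate
23 | [4-(benzyloxy)-3-methoxyphenyl]methanol | OCc1ccc(OCc2ccccc2)c(OC)c1 | starting material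
24 | 1-(benzyloxy)-4-(bromomethyl)-2-methoxybenzene | BrCc1ccc(OCc2ccccc2)c(OC)c1 | intermediate
25 | (2S,5S)-1-{[4-(benzyloxy)-3-methoxyphenyl]methyl}-2,5-dimethylthiolan-1-ium tetrafluoroborate | C[C@H]1CC[C@H](C)[S+]1Cc1ccc(OCc2ccccc2)c(OC)c1.F[B-](F)(F)F | intermediate
26 | 2-(2-{[tert-butyl(dimethyl)silyl]oxy}ethylidene)-5-(Q-methyl)cyclohexane-1,3-dione | COc1ccc([C@@H]2OC[C@@H](CC3CC(=O)C(=CCO[Si](C)(C)C(C)(C)C)C(=O)C3)[C@H]2CO[Si](C(C)C)(C(C)C)C(C)C)cc1OCc1ccccc1 | intermediate (not isolated)
27 | [4-(benzyloxy)-3-methoxyphenyl][(2S,5S)-2,5-dimethylthiolan-1-ium-1-yl]methanide | C[C@H]1CC[C@H](C)[S+]1[CH-]c1ccc(OCc2ccccc2)c(OC)c1 | intermediate (not isolated)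
28 | betaine from 26 and 27: 3-oxocyclohex-1-en-1-olate whose C2 carries CH(CH2OSi-t-BuMe2)–CH(aryl)(thiolanium), stereochemistry as in the SMILES | COc1ccc([C@@H]2OC[C@@H](CC3CC(=O)C([C@H](CO[Si](C)(C)C(C)(C)C)[C@H](c4ccc(OCc5ccccc5)c(OC)c4)[S+]4[C@@H](C)CC[C@@H]4C)=C([O-])C3)[C@H]2CO[Si](C(C)C)(C(C)C)C(C)C)cc1OCc1ccccc1 | intermediate (not isolated)
29 | (2S,3R)-2-[4-(benzyloxy)-3-methoxyphenyl]-3-({[tert-butyl(dimethyl)silyl]oxy}methyl)-6-(Q-methyl)-2,3,6,7-tetrahydro-1-benzofuran-4(5H)-one, both C6 epimers | COc1ccc([C@@H]2OC[C@@H](CC3CC(=O)C4=C(C3)O[C@H](c5ccc(OCc6ccccc6)c(OC)c5)[C@H]4CO[Si](C)(C)C(C)(C)C)[C@H]2CO[Si](C(C)C)(C(C)C)C(C)C)cc1OCc1ccccc1 | intermediate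
30 | 5-(phenylselanyl) derivative of 29 | COc1ccc([C@@H]2OC[C@@H](CC3C([Se]c7ccccc7)C(=O)C4=C(C3)O[C@H](c5ccc(OCc6ccccc6)c(OC)c5)[C@H]4CO[Si](C)(C)C(C)(C)C)[C@H]2CO[Si](C(C)C)(C(C)C)C(C)C)cc1OCc1ccccc1 | intermediate (not isolated)
31 | 5,6-didehydro derivative of 29 (2,3-dihydro-1-benzofuran-4(7H)-one, cross-conjugated dienone) | COc1ccc([C@@H]2OC[C@@H](CC3=CC(=O)C4=C(C3)O[C@H](c5ccc(OCc6ccccc6)c(OC)c5)[C@H]4CO[Si](C)(C)C(C)(C)C)[C@H]2CO[Si](C(C)C)(C(C)C)C(C)C)cc1OCc1ccccc1 | intermediate (not isolated)
32 | (2S,3R)-2-[4-(benzyloxy)-3-methoxyphenyl]-3-({[tert-butyl(dimethyl)silyl]oxy}methyl)-6-(Q-methyl)-2,3-dihydro-1-benzofuran-4-ol | COc1ccc([C@@H]2OC[C@@H](Cc3cc(O)c4c(c3)O[C@H](c5ccc(OCc6ccccc6)c(OC)c5)[C@H]4CO[Si](C)(C)C(C)(C)C)[C@H]2CO[Si](C(C)C)(C(C)C)C(C)C)cc1OCc1ccccc1 | intermediate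
33 | (2S,3R)-2-[4-(benzyloxy)-3-methoxyphenyl]-3-({[tert-butyl(dimethyl)silyl]oxy}methyl)-4-methoxy-6-(Q-methyl)-2,3-dihydro-1-benzofuran | COc1ccc([C@@H]2OC[C@@H](Cc3cc(OC)c4c(c3)O[C@H](c5ccc(OCc6ccccc6)c(OC)c5)[C@H]4CO[Si](C)(C)C(C)(C)C)[C@H]2CO[Si](C(C)C)(C(C)C)C(C)C)cc1OCc1ccccc1 | intermediate
34 | {(2S,3R)-2-[4-(benzyloxy)-3-methoxyphenyl]-6-{[(3S,4S,5R)-5-[3-(benzyloxy)-4-methoxyphenyl]-4-(hydroxymethyl)oxolan-3-yl]methyl}-4-methoxy-2,3-dihydro-1-benzofuran-3-yl}methanol | COc1ccc([C@@H]2OC[C@@H](Cc3cc(OC)c4c(c3)O[C@H](c5ccc(OCc6ccccc6)c(OC)c5)[C@H]4CO)[C@H]2CO)cc1OCc1ccccc1 | intermediate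
35 | {(2S,3R)-2-(4-hydroxy-3-methoxyphenyl)-6-{[(3S,4S,5R)-5-(3-hydroxy-4-methoxyphenyl)-4-(hydroxymethyl)oxolan-3-yl]methyl}-4-methoxy-2,3-dihydro-1-benzofuran-3-yl}methanol | COc1ccc([C@@H]2OC[C@@H](Cc3cc(OC)c4c(c3)O[C@H](c3ccc(O)c(OC)c3)[C@H]4CO)[C@H]2CO)cc1O | target

## Step count and least certain steps

Total: 19 steps. Longest linear sequence: 15 steps (steps 1–10 and 15–19); steps 11–14 form the side branch to salt 25.

**Step 15 (key step, proposed new method).**
- What may go wrong: transfer of the electron-rich benzyl group from the sulfonium salt to the liberated sulfinate or to the dione enolate before the ylide has formed; vinylogous deprotonation of the alkylidene dione at its CH2OSi group, which removes the oxadiene; and, most seriously, weak or reversed facial discrimination by the thiolane in an addition for which no calibration exists, which would lower the diastereomeric purity relative to the oxolane centres.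
- Fallback (known chemistry; sets out from 17 and 23, comes back at 29): alcohol 23 is oxidised with MnO2 to 4-(benzyloxy)-3-methoxybenzaldehyde F1. A Horner–Wadsworth–Emmons reaction with triethyl phosphonoacetate gives ethyl (2E)-3-[4-(benzyloxy)-3-methoxyphenyl]prop-2-enoate F2. Reduction with i-Bu2AlH gives (2E)-3-[4-(benzyloxy)-3-methoxyphenyl]prop-2-en-1-ol F3, which is silylated to its tert-butyldimethylsilyl ether F4. Dione 17 and F4 are then joined with Mn(OAc)3·2H2O (trivalent manganese) in buffered acetic acid, the oxidative radical [3+2] annulation of 1,3-diones with styrene-type alkenes. The dione radical adds to the alkene carbon remote from the aryl group, the benzylic radical is oxidised, and the enol oxygen closes the ring, giving the trans constitution of 29. Nothing controls the absolute sense in this reaction, so 29 forms together with its (2R,3S) isomer F5, a diastereomer because of the oxolane centres, and must be separated from it by chromatography.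

**Step 10.**
- What may go wrong: a second conjugate addition of the dione to the Knoevenagel intermediate before the sulfinic acid traps it, and acid-promoted loss of the silyl group of the aldehyde.
- Fallback (sets out from 17, comes back at 29): 17, 18 and thiophenol are condensed under piperidine catalysis, the known three-component route to isolable 2-(1-phenylsulfanylalkyl)-1,3-diones, which gives the phenyl sulfide F6 without acid. Oxidation with mCPBA gives the phenyl sulfone F7, which takes the place of 19 in step 15 and releases 26, and from it 29, in the same way.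

**Step 16.**
- What may go wrong: enolisation at the vinylogous C7 position instead of C5, and over-oxidation of the electron-rich phenol by the selenium–peroxide mixture once it has formed.
- Fallback (sets out from 29, comes back at 32): Saegusa–Ito dehydrogenation. LiN(i-Pr)2 and Me3SiCl give the cross-conjugated trimethylsilyl dienol ether F8. Pd(OAc)2 (divalent palladium) in MeCN converts it, through a palladium enolate and β-hydride elimination, into dienone 31, which tautomerises to 32 with no peroxide or selenium oxidant in the flask.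

**Step 9.**
- What may go wrong: partial loss of the triisopropylsilyl ether and ionisation of the benzylic oxolane ether during the hot alkaline hydrolysis and the acidic decarboxylation, and incomplete Claisen closure.
- Fallback (sets out from 14, comes back at 17): the annulation is run with diprop-2-en-1-yl propanedioate F9 and NaH in THF, which gives the allyl keto ester F10. Pd(PPh3)4 (zerovalent palladium) and morpholine at room temperature then remove the allyl group, and the β-keto acid loses CO2 under neutral conditions (Tsuji deallylation–decarboxylation), so neither hot alkali nor acid reaches the silyl ether.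

## Further compounds

F1 | step 15 | 4-(benzyloxy)-3-methoxybenzaldehyde | COc1cc(C=O)ccc1OCc1ccccc1
F2 | step 15 | ethyl (2E)-3-[4-(benzyloxy)-3-methoxyphenyl]prop-2-enoate | CCOC(=O)/C=C/c1ccc(OCc2ccccc2)c(OC)c1
F3 | step 15 | (2E)-3-[4-(benzyloxy)-3-methoxyphenyl]prop-2-en-1-ol | OC/C=C/c1ccc(OCc2ccccc2)c(OC)c1
F4 | step 15 | tert-butyl{[(2E)-3-[4-(benzyloxy)-3-methoxyphenyl]prop-2-en-1-yl]oxy}dimethylsilane | CC(C)(C)[Si](C)(C)OC/C=C/c1ccc(OCc2ccccc2)c(OC)c1
F5 | step 15 | (2R,3S) diastereomer of 29 | COc1ccc([C@@H]2OC[C@@H](CC3CC(=O)C4=C(C3)O[C@@H](c5ccc(OCc6ccccc6)c(OC)c5)[C@@H]4CO[Si](C)(C)C(C)(C)C)[C@H]2CO[Si](C(C)C)(C(C)C)C(C)C)cc1OCc1ccccc1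
F6 | step 10 | 2-[2-{[tert-butyl(dimethyl)silyl]oxy}-1-(phenylsulfanyl)ethyl]-5-(Q-methyl)cyclohexane-1,3-dione | COc1ccc([C@@H]2OC[C@@H](CC3CC(=O)C(C(CO[Si](C)(C)C(C)(C)C)Sc4ccccc4)C(=O)C3)[C@H]2CO[Si](C(C)C)(C(C)C)C(C)C)cc1OCc1ccccc1
F7 | step 10 | 2-[1-(benzenesulfonyl)-2-{[tert-butyl(dimethyl)silyl]oxy}ethyl]-5-(Q-methyl)cyclohexane-1,3-dione | COc1ccc([C@@H]2OC[C@@H](CC3CC(=O)C(C(CO[Si](C)(C)C(C)(C)C)S(=O)(=O)c4ccccc4)C(=O)C3)[C@H]2CO[Si](C(C)C)(C(C)C)C(C)C)cc1OCc1ccccc1
F8 | step 16 | 4-(trimethylsilyloxy)-4,5-didehydro dienol ether of 29 | COc1ccc([C@@H]2OC[C@@H](CC3C=C(O[Si](C)(C)C)C4=C(C3)O[C@H](c5ccc(OCc6ccccc6)c(OC)c5)[C@H]4CO[Si](C)(C)C(C)(C)C)[C@H]2CO[Si](C(C)C)(C(C)C)C(C)C)cc1OCc1ccccc1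
F9 | step 9 | diprop-2-en-1-yl propanedioate | C=CCOC(=O)CC(=O)OCC=C
F10 | step 9 | prop-2-en-1-yl 2,4-dioxo-6-(Q-methyl)cyclohexane-1-carboxylate | COc1ccc([C@@H]2OC[C@@H](CC3CC(=O)CC(=O)C3C(=O)OCC=C)[C@H]2CO[Si](C(C)C)(C(C)C)C(C)C)cc1OCc1ccccc1
A1 | alternative 1 | methyl (2S,3S)-6-(benzyloxy)-4-methoxy-2-[3-methoxy-4-(2,2-dimethylpropanoyloxy)phenyl]-2,3-dihydro-1-benzofuran-3-carboxylate (trans) | c1ccccc1COc3cc(OC)c4c(c3)O[C@H](c5ccc(OC(=O)C(C)(C)C)c(OC)c5)[C@H]4C(=O)OC
A2 | alternative 1 | (2S)-7-(benzyloxy)-5-methoxy-2-[3-methoxy-4-(2,2-dimethylpropanoyloxy)phenyl]-2,3-dihydro-4H-chromen-4-one | COc1cc(OCc2ccccc2)cc2O[C@H](c3ccc(OC(=O)C(C)(C)C)c(OC)c3)CC(=O)c12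
A3 | alternative 2 | tetrakis(tert-butyldimethylsilyl) ether of 35 | COc1ccc([C@@H]2OC[C@@H](Cc3cc(OC)c4c(c3)O[C@H](c5ccc(O[Si](C)(C)C(C)(C)C)c(OC)c5)[C@H]4CO[Si](C)(C)C(C)(C)C)[C@H]2CO[Si](C)(C)C(C)(C)C)cc1O[Si](C)(C)C(C)(C)C
A4 | alternative 2 | 4-methoxy-2H-pyran-2-one carrying at C3 the 1-aryl-1-(ethynyloxy)-3-silyloxypropan-2-yl chain and at C6 the oxolan-3-ylmethyl group, all four hydroxy groups as tert-butyldimethylsilyl ethers, stereochemistry as in the SMILES | C#CO[C@H](c1ccc(O[Si](C)(C)C(C)(C)C)c(OC)c1)[C@@H](CO[Si](C)(C)C(C)(C)C)C1=C(OC)C=C(C[C@@H]2CO[C@@H](c3ccc(OC)c(O[Si](C)(C)C(C)(C)C)c3)[C@@H]2CO[Si](C)(C)C(C)(C)C)OC1=O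
A5 | alternative 3 | 35 with both phenols benzylated and the dihydrobenzofuran hydroxymethyl as its tert-butyldimethylsilyl ether | COc1ccc([C@@H]2OC[C@@H](Cc3cc(OC)c4c(c3)O[C@H](c5ccc(OCc6ccccc6)c(OC)c5)[C@H]4CO[Si](C)(C)C(C)(C)C)[C@H]2CO)cc1OCc1ccccc1
A6 | alternative 3 | 2-{[3-(benzyloxy)-4-methoxyphenyl][(2E)-3-(dihydrobenzofuran-6-yl)prop-2-en-1-yloxy]methyl}oxirane, the dihydrobenzofuran being the protected (2S,3R) unit of A5, either epoxide epimer | COc1ccc([C@H](OC/C=C/c2cc(OC)c3c(c2)O[C@H](c2ccc(OCc4ccccc4)c(OC)c2)[C@H]3CO[Si](C)(C)C(C)(C)C)C2CO2)cc1OCc1ccccc1
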